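**Retrosynthetic overview**

- The target is released from its 4',5'-dibenzyl ether by hydrogenolysis; it has no stereocentre.
- Feature carrying the strategy: ring A holds four contiguous oxygenated carbons, C5(OH)–C6(OMe)–C7(OMe)–C8(OMe), clamped between C4a and C8a of the pyranone. This strip is the four-carbon ring of dimethyl squarate: its two methoxy groups become 6- and 7-OMe, the untouched carbonyl becomes the chelated 5-OH, and the attacked, O-methylated carbonyl becomes 8-OMe.
- Ring A is disconnected at C5–C4a (thermal 4π opening of a 4-pyranonyl-4-methoxycyclobutenone, then 6π closure onto pyranone C5) and at C8–C8a (C6 lithiation of a 2-aryl-3-methoxy-4-pyranone, 1,2-addition to the squarate).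
- The arylpyranone is disconnected at C2–C1' by Suzuki–Miyaura coupling of 2-bromo-3-methoxy-4-pyranone (from pyromeconic acid) with the ring B boronic acid (from 3,4-bis(benzyloxy)benzaldehyde).
- Ring order: rings B and C are bought and joined first; ring A is the only ring formed, in the last C–C bond-forming step.

Key step: step 9

Assumption: pyromeconic acid, dimethyl squarate and 3,4-bis(benzyloxy)benzaldehyde are bought, and 2'-hydroxy-3',4',5',6'-tetramethoxyacetophenone (used in one fallback only) is taken as a catalogue compound.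

**Route**

Step 1
Reactants: 1 3,4-bis(benzyloxy)benzaldehyde
Product: 3 3,4-bis(benzyloxy)phenol, via 3,4-bis(benzyloxy)phenyl formate 2 (not isolated)
Conditions: mCPBA, CH2Cl2, 0 °C to rt; NaHCO3 wash; then K2CO3 (cat.), MeOH, rt
Reagents that add atoms: 3-chloroperbenzoic acid (mCPBA), O=C(OO)c1cccc(Cl)c1
Why: Dakin-type Baeyer–Villiger oxidation, in which the electron-rich aryl group migrates in the peracid adduct to give formate 2, which methanol cleaves under carbonate catalysis while the benzyl ethers stay untouched.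

Step 2
Reactants: 3 3,4-bis(benzyloxy)phenol
Product: 4 1,2-bis(benzyloxy)-4-methoxybenzene
Conditions: MeI, K2CO3, acetone, reflux
Reagents that add atoms: iodomethane, CI
Why: Williamson etherification of the phenoxide with iodomethane is routine and leaves the benzyl ethers intact.

Step 3
Reactants: 4 1,2-bis(benzyloxy)-4-methoxybenzene
Product: 5 1-bromo-4,5-bis(benzyloxy)-2-methoxybenzene
Conditions: NBS, MeCN, 0 °C to rt, dark
Reagents that add atoms: N-bromosuccinimide, O=C1CCC(=O)N1Br
Why: Electrophilic aromatic bromination should occur only at the carbon ortho to the methoxy group and para to a benzyloxy group, the most activated position that is not flanked by two substituents.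

Step 4
Reactants: 5 1-bromo-4,5-bis(benzyloxy)-2-methoxybenzene
Product: 8 4,5-bis(benzyloxy)-2-methoxyphenylboronic acid, via aryllithium 6 (not isolated), via lithium aryltriisopropoxyborate 7 (not isolated)
Conditions: n-BuLi, THF, −78 °C; B(OiPr)3, −78 °C to rt; 1 M HCl
Reagents that add atoms: triisopropyl borate, CC(C)OB(OC(C)C)OC(C)C; water, O
Why: Bromine–lithium exchange at −78 °C outruns any deprotonation, and trapping the aryllithium with a trialkyl borate followed by acid hydrolysis is the standard route to an arylboronic acid.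

Step 5
Reactants: 9 3-hydroxy-4H-pyran-4-one (pyromeconic acid)
Product: 10 2-bromo-3-hydroxy-4H-pyran-4-one
Conditions: NBS, MeCN, 0 °C to rt
Reagents that add atoms: N-bromosuccinimide, O=C1CCC(=O)N1Br
Why: The enolic 3-hydroxyl makes C2 the nucleophilic ring carbon (the site of Mannich and aldol reactions of 3-hydroxy-4-pyranones), so electrophilic bromination should give the 2-bromide.

Step 6
Reactants: 10 2-bromo-3-hydroxy-4H-pyran-4-one
Product: 11 2-bromo-3-methoxy-4H-pyran-4-one
Conditions: MeI (excess), K2CO3, acetone, rt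
Reagents that add atoms: iodomethane, CI
Why: Williamson O-alkylation of the acidic enolic hydroxyl, with excess iodomethane at room temperature keeping the oxido anion from displacing the activated bromide of a second molecule.

Step 7
Reactants: 11 2-bromo-3-methoxy-4H-pyran-4-one; 8 4,5-bis(benzyloxy)-2-methoxyphenylboronic acid
Product: 12 2-[4,5-bis(benzyloxy)-2-methoxyphenyl]-3-methoxy-4H-pyran-4-one
Conditions: Pd(OAc)2 (5 mol %), SPhos (10 mol %), K3PO4, toluene/H2O, 80 °C
Reagents that add atoms: none
Why: Suzuki–Miyaura coupling, in which the C2–Br bond (a vinylogous acyl bromide) adds readily to zerovalent palladium and the bulky biarylphosphine speeds transmetalation and reductive elimination of the doubly ortho-substituted pair so that coupling outruns protodeboronation.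

Step 8
Reactants: 12 2-[4,5-bis(benzyloxy)-2-methoxyphenyl]-3-methoxy-4H-pyran-4-one; 13 dimethyl squarate
Product: 16 2,3,4-trimethoxy-4-[6-(4,5-bis(benzyloxy)-2-methoxyphenyl)-5-methoxy-4-oxo-4H-pyran-2-yl]cyclobut-2-en-1-one (racemic), via 6-lithiopyranone 14 (not isolated), via lithium alkoxide adduct 15 (not isolated)
Conditions: LiTMP (lithium 2,2,6,6-tetramethylpiperidide, from the amine and n-BuLi), THF, −78 °C, 15 min; cannulate into 13, THF, −78 °C; MeOTf (1.05 equiv), −78 to −20 °C; aq. NaHCO3
Reagents that add atoms: methyl trifluoromethanesulfonate, COS(=O)(=O)C(F)(F)F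
Why: Deprotonative lithiation by the hindered amide should remove C6–H, the vinylic hydrogen alpha to the ring oxygen and the most acidic one once C2 and C3 are substituted (by analogy with the C2 lithiation of 3-substituted chromones), the vinyllithium then adds 1,2 to one squarate carbonyl and the alkoxide is capped by methyl triflate; the new quaternary carbon forms racemic and becomes aromatic in step 9.

Step 9
Reactants: 16 2,3,4-trimethoxy-4-[6-(4,5-bis(benzyloxy)-2-methoxyphenyl)-5-methoxy-4-oxo-4H-pyran-2-yl]cyclobut-2-en-1-one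
Product: 19 4',5'-bis(benzyloxy)-5-hydroxy-3,6,7,8,2'-pentamethoxyflavone, via dienylketene 17 (not isolated), via 4aH-chromene-4,5-dione 18 (not isolated)
Conditions: degassed toluene, 110 °C, Ar
Reagents that add atoms: none
Why: Proposed new method: heating should cleave the C1–C4 bond of the cyclobutenone by conrotatory 4π electrocyclic opening to the (Z)-dienylketene 17, in which the pyranone C5=C6 bond is the third π unit; thermal disrotatory 6π electrocyclization then bonds the electrophilic ketene carbon to pyranone C5, the nucleophilic β-carbon of the ring enol ether, so the closure is polarity-matched. This closes the six-membered carbocycle, ring A, across C5 and C6 of the pyranone (new bond: flavone C5–C4a) and gives dienone 18, whose single sp3 hydrogen at C4a sits between two carbonyl groups and should be lost at once by enolization to the phenol, held by the hydrogen bond from 5-OH to the C4 carbonyl. The closest known reaction type is the Moore-type thermal ring expansion of 4-aryl- and 4-alkenyl-4-alkoxycyclobutenones (from squarate esters and organolithiums) to annulated hydroquinone monoethers; a 4-oxo-4H-pyran-2-yl group has not been shown as the unsaturated arm. No stereocentre is created, since the racemic quaternary carbon of 16 becomes aromatic C8 and C4a of 18 is flattened on enolization. The step needs inward rotation of the pyranonyl arm, which the outward-rotating C4 methoxy donor enforces, and closure at C5 only, which is secured because the squarate unit sits on C6 and C5–H is its sole neighbouring ring carbon.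

Step 10
Reactants: 19 4',5'-bis(benzyloxy)-5-hydroxy-3,6,7,8,2'-pentamethoxyflavone
Product: 20 5,4',5'-trihydroxy-3,6,7,8,2'-pentamethoxyflavone
Conditions: H2 (1 atm), Pd/C (10 wt %), EtOAc/MeOH, rt
Reagents that add atoms: none
Why: Catalytic hydrogenolysis cleaves only the two benzylic C–O bonds, since methyl ethers, the chelated phenol and the tetrasubstituted chromone double bond are not reduced at 1 atm and room temperature.

**Compound list**

1 | 3,4-bis(benzyloxy)benzaldehyde | O=Cc1ccc(OCc2ccccc2)c(OCc2ccccc2)c1 | starting material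
2 | 3,4-bis(benzyloxy)phenyl formate | O=COc1ccc(OCc2ccccc2)c(OCc2ccccc2)c1 | intermediate
3 | 3,4-bis(benzyloxy)phenol | Oc1ccc(OCc2ccccc2)c(OCc2ccccc2)c1 | intermediate
4 | 1,2-bis(benzyloxy)-4-methoxybenzene | COc1ccc(OCc2ccccc2)c(OCc2ccccc2)c1 | intermediate
5 | 1-bromo-4,5-bis(benzyloxy)-2-methoxybenzene | COc1cc(OCc2ccccc2)c(OCc2ccccc2)cc1Br | intermediate
6 | [4,5-bis(benzyloxy)-2-methoxyphenyl]lithium | COc1cc(OCc2ccccc2)c(OCc2ccccc2)cc1[Li] | intermediate
7 | lithium [4,5-bis(benzyloxy)-2-methoxyphenyl]tri(propan-2-yloxy)borate | [Li+].COc1cc(OCc2ccccc2)c(OCc2ccccc2)cc1[B-](OC(C)C)(OC(C)C)OC(C)C | intermediate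
8 | 4,5-bis(benzyloxy)-2-methoxyphenylboronic acid | COc1cc(OCc2ccccc2)c(OCc2ccccc2)cc1B(O)O | intermediate
9 | 3-hydroxy-4H-pyran-4-one (pyromeconic acid) | O=c1ccocc1O | starting material
10 | 2-bromo-3-hydroxy-4H-pyran-4-one | O=c1ccoc(Br)c1O | intermediate
11 | 2-bromo-3-methoxy-4H-pyran-4-one | COc1c(Br)occc1=O | intermediate
12 | 2-[4,5-bis(benzyloxy)-2-methoxyphenyl]-3-methoxy-4H-pyran-4-one | COc1c(-c2cc(OCc3ccccc3)c(OCc3ccccc3)cc2OC)occc1=O | intermediate
13 | dimethyl squarate (3,4-dimethoxycyclobut-3-ene-1,2-dione) | COC1=C(OC)C(=O)C1=O | starting material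
14 | [6-(4,5-bis(benzyloxy)-2-methoxyphenyl)-5-methoxy-4-oxo-4H-pyran-2-yl]lithium | [Li]c1cc(=O)c(OC)c(-c2cc(OCc3ccccc3)c(OCc3ccccc3)cc2OC)o1 | intermediate
15 | lithium 1-[6-(4,5-bis(benzyloxy)-2-methoxyphenyl)-5-methoxy-4-oxo-4H-pyran-2-yl]-2,3-dimethoxy-4-oxocyclobut-2-en-1-olate (racemic) | [Li+].COC1=C(OC)C([O-])(c2cc(=O)c(OC)c(-c3cc(OCc4ccccc4)c(OCc4ccccc4)cc3OC)o2)C1=O | intermediate
16 | 2,3,4-trimethoxy-4-[6-(4,5-bis(benzyloxy)-2-methoxyphenyl)-5-methoxy-4-oxo-4H-pyran-2-yl]cyclobut-2-en-1-one (racemic) | COC1=C(OC)C(OC)(c2cc(=O)c(OC)c(-c3cc(OCc4ccccc4)c(OCc4ccccc4)cc3OC)o2)C1=O | intermediate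
17 | (3Z)-4-[6-(4,5-bis(benzyloxy)-2-methoxyphenyl)-5-methoxy-4-oxo-4H-pyran-2-yl]-2,3,4-trimethoxybuta-1,3-dien-1-one | O=C=C(OC)/C(OC)=C(/OC)c1cc(=O)c(OC)c(-c2cc(OCc3ccccc3)c(OCc3ccccc3)cc2OC)o1 | intermediate
18 | 2-[4,5-bis(benzyloxy)-2-methoxyphenyl]-3,6,7,8-tetramethoxy-4aH-chromene-4,5-dione (racemic) | COC1=C(OC)C(=O)C2C(=O)C(OC)=C(c3cc(OCc4ccccc4)c(OCc4ccccc4)cc3OC)OC2=C1OC | intermediate
19 | 2-[4,5-bis(benzyloxy)-2-methoxyphenyl]-5-hydroxy-3,6,7,8-tetramethoxy-4H-chromen-4-one (4',5'-di-O-benzyl-5-hydroxy-3,6,7,8,2'-pentamethoxyflavone) | COc1cc(OCc2ccccc2)c(OCc2ccccc2)cc1-c1oc2c(OC)c(OC)c(OC)c(O)c2c(=O)c1OC | intermediate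
20 | 5,4',5'-trihydroxy-3,6,7,8,2'-pentamethoxyflavone (2-(4,5-dihydroxy-2-methoxyphenyl)-5-hydroxy-3,6,7,8-tetramethoxy-4H-chromen-4-one) | COc1cc(O)c(O)cc1-c1oc2c(OC)c(OC)c(OC)c(O)c2c(=O)c1OC | target

**Step count and risks**

Total steps: 10. Longest linear sequence: 8 steps (steps 1, 2, 3, 4, 7, 8, 9, 10, from 1 to 20); the pyranone branch (steps 5 and 6) joins at step 7.

Steps most likely to fail:

1. Step 9 (the labelled key step). After ring opening, the dienylketene may fail to close onto pyranone C5, because the C5=C6 bond is tied into a cross-conjugated, partly aromatic vinylogous ester. The ketene would then be lost to dimerization or to adventitious nucleophiles. The fallback uses known chemistry and builds ring C between a bought ring A ketone and the ring B aldehyde; it sets out from aryl bromide 5 and comes back at 19. Aryllithium 6, generated as in step 4, would be formylated with DMF to 4,5-bis(benzyloxy)-2-methoxybenzaldehyde F1. Claisen–Schmidt condensation of F1 with purchased 2'-hydroxy-3',4',5',6'-tetramethoxyacetophenone (CC(=O)c1c(O)c(OC)c(OC)c(OC)c1OC) under KOH in EtOH should give the 2'-hydroxychalcone F2. Oxidative cyclization with catalytic I2 in DMSO at 130 °C should give 4',5'-bis(benzyloxy)-5,6,7,8,2'-pentamethoxyflavone F3. Epoxidation of its C2=C3 bond with dimethyldioxirane to the 2,3-epoxyflavanone F4, followed by opening with catalytic p-TsOH, should deliver the 3-hydroxyflavone F5. Methylation with MeI and K2CO3 would give the 3,5,6,7,8,2'-hexamethyl ether F6. Chelation-directed cleavage of the 5-O-methyl group peri to the C4 carbonyl with AlCl3 in MeCN should then return 19. Any benzyl ether lost at that stage does no harm, since step 10 removes both.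

2. Step 8. Deprotonation may not stay at C6: removal of C5–H next to the carbonyl with ring opening, or conjugate addition of the lithiated species to unmetalated pyranone, may compete. Methyl triflate may also alkylate the pyranone carbonyl oxygen instead of the alkoxide. The fallback replaces deprotonative lithiation by halogen–metal exchange; it sets out from 12 and comes back at 16. Zincation of 12 with TMPZnCl·LiCl in THF at 25 °C should give the configurationally and thermally robust pyranonylzinc chloride F7. Iodine would convert it into the 6-iodopyranone F8. Iodine–magnesium exchange with iPrMgCl·LiCl at −40 °C would generate the pyranonylmagnesium chloride F9 regiospecifically and free of amide base. Addition of F9 to 13 and NH4Cl quench should give the 4-hydroxycyclobutenone F10. O-Methylation of F10 with MeI and Ag2O, which does not alkylate the pyranone carbonyl irreversibly, would return 16.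

3. Step 7. The electron-rich ortho-methoxy boronic acid may protodeboronate faster than it transmetalates. Aqueous base may also displace the activated bromide or open the pyranone ring. The fallback is a base-free Negishi coupling; it sets out from aryl bromide 5 (with 11 as partner) and comes back at 12. Aryllithium 6 would be transmetalated with ZnCl2 in THF to the arylzinc chloride F11. F11 would be coupled with 11 under Pd(PPh3)4 in THF at 50 °C, without water or base.

**Further compounds**

F1 | step 9 | 4,5-bis(benzyloxy)-2-methoxybenzaldehyde | COc1cc(OCc2ccccc2)c(OCc2ccccc2)cc1C=O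
F2 | step 9 | (E)-3-[4,5-bis(benzyloxy)-2-methoxyphenyl]-1-(2-hydroxy-3,4,5,6-tetramethoxyphenyl)prop-2-en-1-one | COc1cc(OCc2ccccc2)c(OCc2ccccc2)cc1/C=C/C(=O)c1c(O)c(OC)c(OC)c(OC)c1OC
F3 | step 9 | 2-[4,5-bis(benzyloxy)-2-methoxyphenyl]-5,6,7,8-tetramethoxy-4H-chromen-4-one | COc1cc(OCc2ccccc2)c(OCc2ccccc2)cc1-c1cc(=O)c2c(OC)c(OC)c(OC)c(OC)c2o1
F4 | step 9 | 2-[4,5-bis(benzyloxy)-2-methoxyphenyl]-2,3-epoxy-5,6,7,8-tetramethoxychroman-4-one (racemic) | COc1cc(OCc2ccccc2)c(OCc2ccccc2)cc1C12OC1C(=O)c1c(OC)c(OC)c(OC)c(OC)c1O2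
F5 | step 9 | 2-[4,5-bis(benzyloxy)-2-methoxyphenyl]-3-hydroxy-5,6,7,8-tetramethoxy-4H-chromen-4-one | COc1cc(OCc2ccccc2)c(OCc2ccccc2)cc1-c1oc2c(OC)c(OC)c(OC)c(OC)c2c(=O)c1O
F6 | step 9 | 2-[4,5-bis(benzyloxy)-2-methoxyphenyl]-3,5,6,7,8-pentamethoxy-4H-chromen-4-one | COc1cc(OCc2ccccc2)c(OCc2ccccc2)cc1-c1oc2c(OC)c(OC)c(OC)c(OC)c2c(=O)c1OC
F7 | step 8 | chloro[6-(4,5-bis(benzyloxy)-2-methoxyphenyl)-5-methoxy-4-oxo-4H-pyran-2-yl]zinc | Cl[Zn]c1cc(=O)c(OC)c(-c2cc(OCc3ccccc3)c(OCc3ccccc3)cc2OC)o1
F8 | step 8 | 2-[4,5-bis(benzyloxy)-2-methoxyphenyl]-6-iodo-3-methoxy-4H-pyran-4-one | COc1c(-c2cc(OCc3ccccc3)c(OCc3ccccc3)cc2OC)oc(I)cc1=O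
F9 | step 8 | chloro[6-(4,5-bis(benzyloxy)-2-methoxyphenyl)-5-methoxy-4-oxo-4H-pyran-2-yl]magnesium | Cl[Mg]c1cc(=O)c(OC)c(-c2cc(OCc3ccccc3)c(OCc3ccccc3)cc2OC)o1
F10 | step 8 | 4-hydroxy-2,3-dimethoxy-4-[6-(4,5-bis(benzyloxy)-2-methoxyphenyl)-5-methoxy-4-oxo-4H-pyran-2-yl]cyclobut-2-en-1-one (racemic) | COC1=C(OC)C(O)(c2cc(=O)c(OC)c(-c3cc(OCc4ccccc4)c(OCc4ccccc4)cc3OC)o2)C1=O
F11 | step 7 | chloro[4,5-bis(benzyloxy)-2-methoxyphenyl]zinc | COc1cc(OCc2ccccc2)c(OCc2ccccc2)cc1[Zn]Cl
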